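**Retrosynthetic overview**

1. Target 23 ⇐ 1(10)-E olefin 22 by a late, face-selective epoxidation (epoxide ring formed last); 22 ⇐ silyl-protected macrolactone 20.
2. 20 ⇐ dialdehyde 15 + boryl phosphonate 17. One operation makes C7=C11 (Z-selective olefination), C6–C7 (intramolecular allylboration) and O6–C12 (lactonisation), so the ten-membered carbocycle and the γ-lactone form together.
3. 15 ⇐ diol 13 by bis-silylation and double oxidation of the two primary TES ethers.
4. 13 ⇐ aldehyde 8 + (Z)-vinyl iodide 12 (asymmetric Ni/Cr coupling forms C3–C4 and sets C3).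
5. 8 ⇐ (S)-glycidol (C8), acetylene, AlMe3 and oxirane (E-C1=C10 by carboalumination); 12 ⇐ but-2-yne-1,4-diol.

Assumption: C-locants in names and comments are the germacrane locants of the target (ring C1–C10; C11/C12/C13 = lactone α-carbon, C=O and exo-CH2; C14 = CH3 on C10; C15 = carbon on C4), and α/β refer to the usual germacranolide drawing.

**Step 1**
Reactants: 1 (S)-glycidol
Product: 2 (R)-triethyl(oxiran-2-ylmethoxy)silane
Conditions: TESCl, imidazole, CH2Cl2, 0 °C
Reagents that add atoms: chlorotriethylsilane, CC[Si](Cl)(CC)CC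
Why: Imidazole-promoted O-silylation of the primary alcohol; the stereocentre is untouched and only its CIP descriptor changes from S to R.

**Step 2**
Reactants: 2 (R)-triethyl(oxiran-2-ylmethoxy)silane
Product: 3 (R)-1-(triethylsilyloxy)pent-4-yn-2-ol
Conditions: HC≡CH, n-BuLi, THF, −78 °C; BF3·OEt2, then 2, −78 °C
Reagents that add atoms: lithium acetylide (made in the flask from acetylene and n-BuLi), [Li+].[C-]#C
Why: BF3-assisted SN2 opening of the terminal epoxide at its CH2 carbon by the acetylide (Yamaguchi-type alkynylation) leaves the C8 carbinol centre intact, and the cold, non-basic medium avoids silyl migration.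

**Step 3**
Reactants: 3 (R)-1-(triethylsilyloxy)pent-4-yn-2-ol
Product: 6 (2R,4E)-4-methyl-1-(triethylsilyloxy)hept-4-ene-2,7-diol, via alkenylalane 4 (not isolated), via lithium alkenylalanate 5 (not isolated)
Conditions: Me3Al, Cp2ZrCl2 (cat.), CH2Cl2, 0 °C → rt; n-BuLi, hexane–THF, −30 °C; oxirane, → rt; Rochelle salt
Reagents that add atoms: trimethylaluminium, C[Al](C)C; oxirane, C1CO1
Why: Negishi Zr-catalysed syn-carboalumination puts CH3 on the internal and Al on the terminal alkyne carbon, and the derived alanate opens oxirane with retention, so only the E-trisubstituted C1=C10 olefin forms.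

**Step 4**
Reactants: 6 (2R,4E)-4-methyl-1-(triethylsilyloxy)hept-4-ene-2,7-diol
Product: 7 (3E,6R)-6-hydroxy-4-methyl-7-(triethylsilyloxy)hept-3-enal
Conditions: TEMPO (cat.), PhI(OAc)2, CH2Cl2, rt
Reagents that add atoms: none
Why: The oxoammonium (TEMPO) oxidation takes the unhindered primary alcohol much faster than the secondary one and leaves the TES ether and the olefin alone.

**Step 5**
Reactants: 7 (3E,6R)-6-hydroxy-4-methyl-7-(triethylsilyloxy)hept-3-enal
Product: 8 (2R,4E)-4-methyl-7-oxo-1-(triethylsilyloxy)hept-4-en-2-yl 2-methylprop-2-enoate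
Conditions: methacrylic anhydride, pyridine, DMAP (cat.), CH2Cl2, 0 °C
Reagents that add atoms: methacrylic anhydride, C=C(C)C(=O)OC(=O)C(C)=C
Why: DMAP-catalysed acylation of the only free hydroxyl installs the C8 methacrylate of the target early, where it also serves as the protecting group.

**Step 6**
Reactants: 9 but-2-yne-1,4-diol
Product: 10 4-(tert-butyldimethylsilyloxy)but-2-yn-1-ol
Conditions: NaH (1 equiv), TBSCl (1 equiv), THF, 0 °C → rt
Reagents that add atoms: tert-butyl(chloro)dimethylsilane, CC(C)(C)[Si](C)(C)Cl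
Why: Monosilylation of the symmetrical diol through its mono-sodium alkoxide (O-silylation).

**Step 7**
Reactants: 10 4-(tert-butyldimethylsilyloxy)but-2-yn-1-ol
Product: 12 (Z)-4-(tert-butyldimethylsilyloxy)-3-iodobut-2-en-1-ol, via cyclic alkenylaluminate 11 (not isolated)
Conditions: Red-Al, THF, 0 °C; then I2, −78 → 0 °C
Reagents that add atoms: iodine, II
Why: Hydroxyl-directed trans-hydroalumination delivers hydride to the proximal alkyne carbon through a five-membered aluminate, and iodinolysis with retention puts iodine on C4 cis to C6 (and C15 trans to C6), the geometry of the target's C4=C5.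

**Step 8**
Reactants: 8 (2R,4E)-4-methyl-7-oxo-1-(triethylsilyloxy)hept-4-en-2-yl 2-methylprop-2-enoate; 12 (Z)-4-(tert-butyldimethylsilyloxy)-3-iodobut-2-en-1-ol
Product: 13 (2R,4E,7S,8Z)-8-[(tert-butyldimethylsilyloxy)methyl]-7,10-dihydroxy-4-methyl-1-(triethylsilyloxy)deca-4,8-dien-2-yl 2-methylprop-2-enoate
Conditions: CrCl2, NiCl2 (cat.), chiral oxazoline–sulfonamide ligand, Et3N, THF–MeCN, rt
Reagents that add atoms: none
Why: Nozaki–Hiyama–Kishi reaction: Ni inserts into the C–I bond with retention of the Z geometry and the vinyl–Cr(III) species adds to the aldehyde; the chiral sulfonamide ligand on chromium (reagent control, the antipode that gives 3S) sets C3, since the remote C8 centre exerts no bias.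

**Step 9**
Reactants: 13 (the 7,10-diol)
Product: 14 (2R,4E,7S,8Z)-8-[(tert-butyldimethylsilyloxy)methyl]-4-methyl-1,7,10-tris(triethylsilyloxy)deca-4,8-dien-2-yl 2-methylprop-2-enoate
Conditions: TESOTf, 2,6-lutidine, CH2Cl2, −78 °C
Reagents that add atoms: triethylsilyl trifluoromethanesulfonate, CC[Si](CC)(CC)OS(=O)(=O)C(F)(F)F
Why: O-silylation of both hydroxyls; the C3–OTES group is the protecting group and the primary C6–OTES group a latent aldehyde.

**Step 10**
Reactants: 14 (the tris-TES ether)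
Product: 15 (2R,4E,7S,8Z)-8-[(tert-butyldimethylsilyloxy)methyl]-4-methyl-1,10-dioxo-7-(triethylsilyloxy)deca-4,8-dien-2-yl 2-methylprop-2-enoate
Conditions: (COCl)2, DMSO, CH2Cl2, −78 → −40 °C; i-Pr2NEt, −78 → 0 °C
Reagents that add atoms: none
Why: Swern oxidation of primary triethylsilyl ethers: chlorodimethylsulfonium chloride exchanges only with the two unhindered primary O–SiEt3 groups, whose alkoxysulfonium salts collapse to the C7 and C6 aldehydes, while the secondary TES and the TBS ether survive and Hünig's base at low temperature avoids C8 epimerisation and enal isomerisation.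

**Step 11**
Reactants: 16 methyl 2-[bis(2,2,2-trifluoroethoxy)phosphoryl]acetate
Product: 17 methyl 2-[bis(2,2,2-trifluoroethoxy)phosphoryl]-3-(4,4,5,5-tetramethyl-1,3,2-dioxaborolan-2-yl)propanoate (racemic)
Conditions: NaH, THF, 0 °C; ICH2Bpin, 0 °C → rt
Reagents that add atoms: 2-(iodomethyl)-4,4,5,5-tetramethyl-1,3,2-dioxaborolane, ICB1OC(C)(C)C(C)(C)O1
Why: C-alkylation of the stabilised phosphonate carbanion with the highly SN2-reactive α-halomethylboronate (enolate alkylation).

**Step 12**
Reactants: 15 (the C7/C6 dialdehyde); 17 (the boryl phosphonate)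
Product: 20 15-(tert-butyldimethylsilyloxy)-8β-(methacryloyloxy)-3β-(triethylsilyloxy)germacra-1(10)E,4Z,11(13)-trien-12,6α-olide, via allylboronate 18 (not isolated), via O-boryl hydroxy ester 19 (not isolated)
Conditions: 17, KHMDS, 18-crown-6, THF, −78 °C; 15, −78 °C; cold transfer into toluene (1 mM, BHT), 85 °C
Reagents that add atoms: none
Why: Proposed new method: the potassium salt of 17 olefinates the more electrophilic α-acyloxy aliphatic aldehyde (C7) and leaves the hindered conjugated C6 enal alone, giving the 2-(borylmethyl)enoate 18 with the ester cis to C8 (Still–Gennari Z-selective Horner–Wadsworth–Emmons reaction); on dilution and heating this γ-substituted 2-alkoxycarbonyl allylboronate adds through C7 to the C6 aldehyde in a closed chair Zimmerman–Traxler transition state in which C8 (trans to CH2B, an E-crotyl-type reagent) and the aldehyde substituent C5 are both equatorial and gauche, which the six-atom tether can span, so the anti adduct with the 6,7-trans relationship forms; A(1,3) strain with the cis ester keeps H8 in the olefin plane and the aldehyde enters anti to the C9 chain, which gives 7α-H next to the fixed 8β-acyloxy centre (6R,7S,8R); the borate 19 then lactonises onto the ester, so the ten-membered ring and the γ-lactone close in one operation; the closest known reactions are the Still–Gennari olefination with α-substituted phosphonates and the thermal allylboration–lactonisation of aldehydes with 2-alkoxycarbonyl allylboronates to α-methylene-γ-butyrolactones.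

**Step 13**
Reactants: 20 (the bis-silyl macrolactone)
Product: 21 3β,15-dihydroxy-8β-(methacryloyloxy)germacra-1(10)E,4Z,11(13)-trien-12,6α-olide
Conditions: HF·pyridine, pyridine, THF, 0 °C → rt
Reagents that add atoms: none
Why: Fluoride-mediated desilylation removes the TES and TBS ethers; buffered HF·pyridine is compatible with the α-methylene lactone and the methacrylate.

**Step 14**
Reactants: 21 (the 3,15-diol)
Product: 22 3β-hydroxy-8β-(methacryloyloxy)-15-oxogermacra-1(10)E,4E,11(13)-trien-12,6α-olide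
Conditions: TEMPO (cat.), PhI(OAc)2, CH2Cl2, rt
Reagents that add atoms: none
Why: The oxoammonium (TEMPO) oxidation converts the primary allylic alcohol to the enal and leaves the secondary allylic C3 alcohol; the olefin geometry is unchanged (only the CIP label changes from 4Z to 4E).

**Step 15**
Reactants: 22 (the hydroxy enal)
Product: 23 (1R,3S,6R,7R,8R,10R)-1β,10α-epoxy-3β-hydroxy-8β-(methacryloyloxy)-15-oxogermacra-4E,11(13)-dien-12,6α-olide (target)
Conditions: mCPBA, NaHCO3, CH2Cl2, 0 °C
Reagents that add atoms: 3-chloroperbenzoic acid, OOC(=O)c1cccc(Cl)c1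
Why: Prilezhaev epoxidation: only the electron-rich 1(10)-olefin reacts (the 4-ene is an enal, the other two olefins are acrylates); the E olefin gives the trans epoxide stereospecifically, and peracid attack on the exposed outer face of the ring, helped by hydrogen bonding to the homoallylic 3β-OH, gives the 1β,10α (1R,10R) isomer, with buffering to prevent 3-OH/epoxide cyclisation.

**Compound list**

1 | (S)-glycidol | OC[C@H]1CO1 | starting material
2 | (R)-triethyl(oxiran-2-ylmethoxy)silane | CC[Si](CC)(CC)OC[C@H]1CO1 | intermediate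
3 | (R)-1-(triethylsilyloxy)pent-4-yn-2-ol | CC[Si](CC)(CC)OC[C@H](O)CC#C | intermediate
4 | (E)-alkenyl(dimethyl)alane from syn-methylalumination of 3 (O–AlMe2 alkoxide) | CC[Si](CC)(CC)OC[C@H](O[Al](C)C)C/C(C)=C/[Al](C)C | intermediate (not isolated)
5 | lithium butyl ate complex of 4 | [Li+].CC[Si](CC)(CC)OC[C@H](O[Al](C)C)C/C(C)=C/[Al-](C)(C)CCCC | intermediate (not isolated)
6 | (2R,4E)-4-methyl-1-(triethylsilyloxy)hept-4-ene-2,7-diol | CC[Si](CC)(CC)OC[C@H](O)C/C(C)=C/CCO | intermediate
7 | (3E,6R)-6-hydroxy-4-methyl-7-(triethylsilyloxy)hept-3-enal | CC[Si](CC)(CC)OC[C@H](O)C/C(C)=C/CC=O | intermediate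
8 | (2R,4E)-4-methyl-7-oxo-1-(triethylsilyloxy)hept-4-en-2-yl 2-methylprop-2-enoate | C=C(C)C(=O)O[C@@H](CO[Si](CC)(CC)CC)C/C(C)=C/CC=O | intermediate
9 | but-2-yne-1,4-diol | OCC#CCO | starting material
10 | 4-(tert-butyldimethylsilyloxy)but-2-yn-1-ol | CC(C)(C)[Si](C)(C)OCC#CCO | intermediate
11 | sodium 2,2-bis(2-methoxyethoxy)-3-[(tert-butyldimethylsilyloxy)methyl]-2,5-dihydro-1,2-oxaluminol-2-uide | [Na+].COCCO[Al-]1(OCCOC)OCC=C1CO[Si](C)(C)C(C)(C)C | intermediate (not isolated)
12 | (Z)-4-(tert-butyldimethylsilyloxy)-3-iodobut-2-en-1-ol | OC/C=C(\I)CO[Si](C)(C)C(C)(C)C | intermediate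
13 | (2R,4E,7S,8Z)-8-[(tert-butyldimethylsilyloxy)methyl]-7,10-dihydroxy-4-methyl-1-(triethylsilyloxy)deca-4,8-dien-2-yl 2-methylprop-2-enoate | C=C(C)C(=O)O[C@@H](CO[Si](CC)(CC)CC)C/C(C)=C/C[C@H](O)/C(CO[Si](C)(C)C(C)(C)C)=C\CO | intermediate
14 | (2R,4E,7S,8Z)-8-[(tert-butyldimethylsilyloxy)methyl]-4-methyl-1,7,10-tris(triethylsilyloxy)deca-4,8-dien-2-yl 2-methylprop-2-enoate | C=C(C)C(=O)O[C@@H](CO[Si](CC)(CC)CC)C/C(C)=C/C[C@H](O[Si](CC)(CC)CC)/C(CO[Si](C)(C)C(C)(C)C)=C\CO[Si](CC)(CC)CC | intermediate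
15 | (2R,4E,7S,8Z)-8-[(tert-butyldimethylsilyloxy)methyl]-4-methyl-1,10-dioxo-7-(triethylsilyloxy)deca-4,8-dien-2-yl 2-methylprop-2-enoate | C=C(C)C(=O)O[C@@H](C=O)C/C(C)=C/C[C@H](O[Si](CC)(CC)CC)/C(CO[Si](C)(C)C(C)(C)C)=C\C=O | intermediate
16 | methyl 2-[bis(2,2,2-trifluoroethoxy)phosphoryl]acetate | COC(=O)CP(=O)(OCC(F)(F)F)OCC(F)(F)F | starting material
17 | methyl 2-[bis(2,2,2-trifluoroethoxy)phosphoryl]-3-(4,4,5,5-tetramethyl-1,3,2-dioxaborolan-2-yl)propanoate (racemic) | COC(=O)C(CB1OC(C)(C)C(C)(C)O1)P(=O)(OCC(F)(F)F)OCC(F)(F)F | intermediate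
18 | methyl (2Z,4R,6E,9S,10Z)-10-[(tert-butyldimethylsilyloxy)methyl]-4-(methacryloyloxy)-6-methyl-12-oxo-2-[(pinacolboryl)methyl]-9-(triethylsilyloxy)dodeca-2,6,10-trienoate | C=C(C)C(=O)O[C@@H](/C=C(/CB1OC(C)(C)C(C)(C)O1)C(=O)OC)C/C(C)=C/C[C@H](O[Si](CC)(CC)CC)/C(CO[Si](C)(C)C(C)(C)C)=C\C=O | intermediate (not isolated)
19 | methyl 15-(tert-butyldimethylsilyloxy)-8β-(methacryloyloxy)-6α-(pinacolboryloxy)-3β-(triethylsilyloxy)germacra-1(10)E,4Z,11(13)-trien-12-oate | C=C(C)C(=O)O[C@@H]1C/C(C)=C/C[C@H](O[Si](CC)(CC)CC)/C(CO[Si](C)(C)C(C)(C)C)=C\[C@@H](OB2OC(C)(C)C(C)(C)O2)[C@@H]1C(=C)C(=O)OC | intermediate (not isolated)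
20 | 15-(tert-butyldimethylsilyloxy)-8β-(methacryloyloxy)-3β-(triethylsilyloxy)germacra-1(10)E,4Z,11(13)-trien-12,6α-olide (3S,6R,7R,8R) | C=C(C)C(=O)O[C@@H]1C/C(C)=C/C[C@H](O[Si](CC)(CC)CC)/C(CO[Si](C)(C)C(C)(C)C)=C\[C@H]2OC(=O)C(=C)[C@@H]21 | intermediate
21 | 3β,15-dihydroxy-8β-(methacryloyloxy)germacra-1(10)E,4Z,11(13)-trien-12,6α-olide | C=C(C)C(=O)O[C@@H]1C/C(C)=C/C[C@H](O)/C(CO)=C\[C@H]2OC(=O)C(=C)[C@@H]21 | intermediate
22 | 3β-hydroxy-8β-(methacryloyloxy)-15-oxogermacra-1(10)E,4E,11(13)-trien-12,6α-olide | C=C(C)C(=O)O[C@@H]1C/C(C)=C/C[C@H](O)/C(C=O)=C\[C@H]2OC(=O)C(=C)[C@@H]21 | intermediate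
23 | (1R,3S,6R,7R,8R,10R)-1β,10α-epoxy-3β-hydroxy-8β-(methacryloyloxy)-15-oxogermacra-4E,11(13)-dien-12,6α-olide | C=C(C)C(=O)O[C@@H]1C[C@@]2(C)O[C@@H]2C[C@H](O)/C(C=O)=C\[C@H]2OC(=O)C(=C)[C@@H]21 | target

**Step count**

Total: 15 steps. Longest linear sequence: 12 steps (steps 1–5, 8–10, 12–15, from 1).

**Steps most likely to fail, with fallbacks**

Step 12 (tandem olefination–allylboration–lactonisation). The olefination may not discriminate the two aldehydes or give the wrong geometry, and the ten-membered allylboration may be too slow. The fallback sets out from 15 and builds the acrylate unit stepwise. A DABCO-mediated Morita–Baylis–Hillman reaction with methyl acrylate, which selects the α-acyloxy aldehyde, gives the C7-hydroxy ester F1. NBS/Me2S converts it by SN2' displacement into the (Z)-2-(bromomethyl)enoate F2. CrCl2 in THF–DMF at 1 mM then closes the ring by an intramolecular Nozaki–Hiyama–Kishi allylation with lactonisation of the chromium alkoxide, which comes back to the route at 20.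

Step 8 (ligand-controlled C3 configuration). If the chiral chromium complex gives poor selectivity, the fallback sets out from 8 and 12. They are coupled without the ligand to the C3-epimeric diol F3. The primary allylic hydroxyl is silylated selectively (TESCl, imidazole, −40 °C) to the mono-TES ether F4. Dess–Martin oxidation of the remaining secondary allylic alcohol gives the enone F5, and (R)-Me-CBS/catecholborane reduces it to the (3S)-alcohol F6 (the alkenyl group acts as the large substituent). Silylation with TESOTf comes back to the route at 14.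

Step 15 (face of the epoxidation). If the peracid attacks the other face of the 1(10)-olefin, the fallback sets out from 22. NBS in aqueous THF puts Br+ on that same accessible face and water opens the bromonium ion at the tertiary C10, giving the bromohydrin F7. Ag2O then closes the epoxide with inversion at C1, so the oxygen ends on the face opposite to the one the electrophile attacked. This is the diastereomer complementary to the peracid product and comes back to the route at 23.

**Further compounds**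

F1 | step 12 | methyl (4R,6E,9S,10Z)-10-[(tert-butyldimethylsilyloxy)methyl]-3-hydroxy-4-(methacryloyloxy)-6-methyl-2-methylidene-12-oxo-9-(triethylsilyloxy)dodeca-6,10-dienoate (C3 epimers) | C=C(C)C(=O)O[C@@H](C(O)C(=C)C(=O)OC)C/C(C)=C/C[C@H](O[Si](CC)(CC)CC)/C(CO[Si](C)(C)C(C)(C)C)=C\C=O
F2 | step 12 | methyl (2Z,4R,6E,9S,10Z)-2-(bromomethyl)-10-[(tert-butyldimethylsilyloxy)methyl]-4-(methacryloyloxy)-6-methyl-12-oxo-9-(triethylsilyloxy)dodeca-2,6,10-trienoate | C=C(C)C(=O)O[C@@H](/C=C(\CBr)C(=O)OC)C/C(C)=C/C[C@H](O[Si](CC)(CC)CC)/C(CO[Si](C)(C)C(C)(C)C)=C\C=O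
F3 | step 8 | C7-epimeric mixture of 13 (C3 in germacrane locants) | C=C(C)C(=O)O[C@@H](CO[Si](CC)(CC)CC)C/C(C)=C/CC(O)/C(CO[Si](C)(C)C(C)(C)C)=C\CO
F4 | step 8 | 10-O-triethylsilyl ether of F3 | C=C(C)C(=O)O[C@@H](CO[Si](CC)(CC)CC)C/C(C)=C/CC(O)/C(CO[Si](C)(C)C(C)(C)C)=C\CO[Si](CC)(CC)CC
F5 | step 8 | (2R,4E,8Z)-8-[(tert-butyldimethylsilyloxy)methyl]-4-methyl-7-oxo-1,10-bis(triethylsilyloxy)deca-4,8-dien-2-yl 2-methylprop-2-enoate | C=C(C)C(=O)O[C@@H](CO[Si](CC)(CC)CC)C/C(C)=C/CC(=O)/C(CO[Si](C)(C)C(C)(C)C)=C\CO[Si](CC)(CC)CC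
F6 | step 8 | (2R,4E,7S,8Z)-8-[(tert-butyldimethylsilyloxy)methyl]-7-hydroxy-4-methyl-1,10-bis(triethylsilyloxy)deca-4,8-dien-2-yl 2-methylprop-2-enoate | C=C(C)C(=O)O[C@@H](CO[Si](CC)(CC)CC)C/C(C)=C/C[C@H](O)/C(CO[Si](C)(C)C(C)(C)C)=C\CO[Si](CC)(CC)CC
F7 | step 15 | 1α-bromo-3β,10α-dihydroxy-8β-(methacryloyloxy)-15-oxogermacra-4E,11(13)-dien-12,6α-olide | C=C(C)C(=O)O[C@@H]1C[C@@](C)(O)[C@@H](Br)C[C@H](O)/C(C=O)=C\[C@H]2OC(=O)C(=C)[C@@H]21
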